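**Plan**

1. Retrosynthesis first unmasks the ring B acid from a benzyl ester, then cuts the aryl ester C(=O)–O bond between the C1 carbonyl of ring A and O4 of ring B, giving 2,4-dimethoxy-6-pentylbenzoic acid and benzyl 4-hydroxy-2-methoxy-6-propylbenzoate.
2. Each benzene ring is then opened at C3–C4: the C4 oxygen is read as an ester carbonyl, C3–H as the methyl group of an acetoacetate whose ketone oxygen is already the C2 methyl ether, and C1 as its ester-bearing α-carbon, so the open form is a 3-alkyl-4-(1-methoxyethylidene)pent-2-enedioate.
3. That chain is cut at C1–C6 into an acetoacetate and an alk-2-ynoate, by way of a 6-methyl-2-pyranone that holds the enoate cis.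
4. Forward, ring A arises first: pyranone, methoxide opening with O-methylation, C3–C4 Dieckmann closure (steps 1–3), then O-methylation at C4 and saponification (steps 4, 5); ring B arises by the same three operations in a benzyl ester series (steps 6–8), with O4 free and O2 methylated.
5. The two rings are joined by mixed-anhydride esterification (step 9) and the benzyl ester is removed by hydrogenolysis (step 10).
6. The target has no stereocentre; the only stereochemical requirement on the way, the cis enoate of the ring-closure precursors, comes from the pyranone ring.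

Key step: step 3

Remark on the chemistry: ring numbering (C1 carboxyl carbon, C2 OMe, C3 H, C4 oxygen, C5 H, C6 alkyl) is used for the open-chain compounds as well. The enol ether geometry of 6 and 16 is drawn as inherited from the pyranone; it is lost in the dienolate, so either isomer should serve. Compounds 1, 2, 11 and 12 are taken as commercial.

**Route**

Step 1
Reactants: 1 methyl acetoacetate; 2 methyl oct-2-ynoate
Product: 4 methyl 2-methyl-6-oxo-4-pentyl-6H-pyran-3-carboxylate, via Michael adduct 3 (not isolated)
Conditions: KOtBu (1.05 equiv), THF/t-BuOH, 0 → 40 °C; AcOH; then TsOH·H2O (cat.), toluene, 80 °C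
Reagents that add atoms: none
Why: Michael addition of the acetoacetate enolate to the β-carbon of the alkynoate gives a stabilised adduct anion, and after acidification the enol oxygen of the cis isomer (the isomers interconvert through the enol) lactonises onto the enoate ester with loss of methanol, which is the classical 2-pyranone synthesis from β-keto esters and acetylenic esters.

Step 2
Reactants: 4 methyl 2-methyl-6-oxo-4-pentyl-6H-pyran-3-carboxylate
Product: 6 dimethyl (2Z,4E)-4-(1-methoxyethylidene)-3-pentylpent-2-enedioate, via ring-opened sodium enolate 5 (not isolated)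
Conditions: NaOMe (1.05 equiv), THF, −20 → 0 °C; then DMPU, Me2SO4 (1.5 equiv), 0 °C → rt
Reagents that add atoms: sodium methoxide, [Na+].[O-]C; dimethyl sulfate, COS(=O)(=O)OC
Why: Methoxide opens the enol lactone by acyl substitution (lactone methanolysis) to the acetoacetate-type enolate with both double bonds in the geometry they had in the ring, and hard dimethyl sulfate in a dipolar aprotic medium should alkylate this hindered, fully substituted enolate on oxygen (O-alkylation of a β-keto ester enolate).

Step 3
Reactants: 6 dimethyl (2Z,4E)-4-(1-methoxyethylidene)-3-pentylpent-2-enedioate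
Product: 8 methyl 4-hydroxy-2-methoxy-6-pentylbenzoate, via cyclohexadienone 7 (not isolated)
Conditions: KOtBu (2.5 equiv), THF (0.05 M), 0 °C → rt; then 1 M HCl
Reagents that add atoms: none
Why: tert-Butoxide reversibly deprotonates the allylic methyl group (the γ-position of the β-methoxy enoate), and the terminal carbon of the dienolate, free to rotate about the former enol ether double bond, adds to the ester carbonyl held cis on the C5=C6 double bond; expulsion of methoxide gives dienone 7, whose deprotonation to the phenoxide is the irreversible sink and uses the second equivalent of base. The closest known reaction type is the Dieckmann (intramolecular Claisen) cyclisation of γ-deprotonated β-methoxy enoates onto esters, by which resorcylates are made from enol-ether-masked polycarbonyl chains. Ring A closes by a 6-exo-trig acyl substitution that forms its C3–C4 bond. No stereocentre is created. The step needs γ- rather than α-acylation and a cis enoate: every other pairing of carbanion and ester within the molecule would close a four-membered ring and reverts, the cis geometry is inherited from the pyranone and can be restored through the dienolate on the pentyl side, and the methyl enol ether keeps the C2 oxygen differentiated and blocks relactonisation.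

Step 4
Reactants: 8 methyl 4-hydroxy-2-methoxy-6-pentylbenzoate
Product: 9 methyl 2,4-dimethoxy-6-pentylbenzoate
Conditions: Me2SO4 (1.2 equiv), K2CO3, acetone, reflux
Reagents that add atoms: dimethyl sulfate, COS(=O)(=O)OC
Why: Williamson O-methylation of the free, unhindered C4 phenoxide completes the 2,4-dimethoxy pattern of ring A without touching the ester.

Step 5
Reactants: 9 methyl 2,4-dimethoxy-6-pentylbenzoate
Product: 10 2,4-dimethoxy-6-pentylbenzoic acid
Conditions: KOH (5 equiv), DMSO/H2O, 90 °C; then 1 M HCl, 0 °C
Reagents that add atoms: potassium hydroxide, [K+].[OH-]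
Why: Saponification of the di-ortho-substituted methyl ester needs hot KOH in aqueous DMSO, conditions under which aryl methyl ethers are stable, and cold acidification should avoid decarboxylation of the electron-rich acid.

Step 6
Reactants: 11 benzyl acetoacetate; 12 methyl hex-2-ynoate
Product: 14 benzyl 2-methyl-6-oxo-4-propyl-6H-pyran-3-carboxylate, via Michael adduct 13 (not isolated)
Conditions: KOtBu (1.05 equiv), THF/t-BuOH, 0 → 40 °C; AcOH; then TsOH·H2O (cat.), toluene, 80 °C
Reagents that add atoms: none
Why: This is the Michael addition–lactonisation of step 1, run with tert-butoxide in tert-butanol so that the benzyl ester, present as its enolate throughout the basic phase and as a doubly flanked, cross-conjugated ester in the pyranone, is not exchanged.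

Step 7
Reactants: 14 benzyl 2-methyl-6-oxo-4-propyl-6H-pyran-3-carboxylate
Product: 16 5-benzyl 1-methyl (2Z,4E)-4-(1-methoxyethylidene)-3-propylpent-2-enedioate, via ring-opened sodium enolate 15 (not isolated)
Conditions: NaOMe (1.0 equiv), THF, −20 → 0 °C; then DMPU, Me2SO4 (1.5 equiv), 0 °C → rt
Reagents that add atoms: sodium methoxide, [Na+].[O-]C; dimethyl sulfate, COS(=O)(=O)OC
Why: As in step 2, the single equivalent of methoxide should be consumed by the enol-lactone carbonyl (lactone methanolysis), which is far more electrophilic than the benzyl ester (a vinylogous carbonate between two substituents, and part of the enolate after opening), and O-alkylation of the β-keto ester enolate with dimethyl sulfate then gives the mixed diester.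

Step 8
Reactants: 16 5-benzyl 1-methyl (2Z,4E)-4-(1-methoxyethylidene)-3-propylpent-2-enedioate
Product: 18 benzyl 4-hydroxy-2-methoxy-6-propylbenzoate, via cyclohexadienone 17 (not isolated)
Conditions: KOtBu (2.5 equiv), THF (0.05 M), 0 °C → rt; then 1 M HCl
Reagents that add atoms: none
Why: The vinylogous Dieckmann closure of step 3 is repeated on the propyl homologue, the dienolate from the allylic methyl group attacking the cis methyl ester in a 6-exo-trig acyl substitution (C3–C4 bond of ring B) before methoxide loss and aromatisation, which should deliver O4 free and O2 methylated while the hindered benzyl ester is kept.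

Step 9
Reactants: 10 2,4-dimethoxy-6-pentylbenzoic acid; 18 benzyl 4-hydroxy-2-methoxy-6-propylbenzoate
Product: 20 benzyl 4-[(2,4-dimethoxy-6-pentylbenzoyl)oxy]-2-methoxy-6-propylbenzoate, via mixed trifluoroacetic anhydride 19 (not isolated)
Conditions: (CF3CO)2O (4 equiv), toluene, 0 °C → rt
Reagents that add atoms: none
Why: Esterification through the mixed trifluoroacetic anhydride (in effect the acylium ion of the electron-rich 2,6-disubstituted acid) is the standard depside coupling, should acylate the only free hydroxyl of 18, and the benzyl ester tolerates the trifluoroacetic acid formed.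

Step 10
Reactants: 20 benzyl 4-[(2,4-dimethoxy-6-pentylbenzoyl)oxy]-2-methoxy-6-propylbenzoate
Product: 21 4-[(2,4-dimethoxy-6-pentylbenzoyl)oxy]-2-methoxy-6-propylbenzoic acid
Conditions: H2 (1 atm), 10% Pd/C, EtOAc, rt
Reagents that add atoms: none
Why: Hydrogenolysis of the benzyl ester over Pd/C frees the ring B carboxylic acid under neutral conditions that leave the aryl ester, the methyl ethers and both alkyl chains untouched.

**Compound list**

1 | methyl acetoacetate | CC(=O)CC(=O)OC | starting material
2 | methyl oct-2-ynoate | CCCCCC#CC(=O)OC | starting material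
3 | dimethyl (2Z)-4-acetyl-3-pentylpent-2-enedioate (Michael adduct, cis-enoate isomer drawn; C4 enolisable and not configured) | CCCCC/C(=C/C(=O)OC)/C(C(C)=O)C(=O)OC | intermediate (not isolated)
4 | methyl 2-methyl-6-oxo-4-pentyl-6H-pyran-3-carboxylate | CCCCCC1=CC(=O)OC(C)=C1C(=O)OC | intermediate
5 | sodium enolate of dimethyl (2Z)-4-acetyl-3-pentylpent-2-enedioate (ring-opened 4, ring geometry retained) | CCCCC/C(=C/C(=O)OC)/C(C(=O)OC)=C(\[O-])C.[Na+] | intermediate (not isolated)
6 | dimethyl (2Z,4E)-4-(1-methoxyethylidene)-3-pentylpent-2-enedioate | CCCCC/C(=C/C(=O)OC)/C(C(=O)OC)=C(\OC)C | intermediate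
7 | methyl 2-methoxy-4-oxo-6-pentylcyclohexa-1,5-diene-1-carboxylate | CCCCCC1=CC(=O)CC(OC)=C1C(=O)OC | intermediate (not isolated)
8 | methyl 4-hydroxy-2-methoxy-6-pentylbenzoate | CCCCCc1cc(O)cc(OC)c1C(=O)OC | intermediate
9 | methyl 2,4-dimethoxy-6-pentylbenzoate | CCCCCc1cc(OC)cc(OC)c1C(=O)OC | intermediate
10 | 2,4-dimethoxy-6-pentylbenzoic acid | CCCCCc1cc(OC)cc(OC)c1C(=O)O | intermediate
11 | benzyl acetoacetate | CC(=O)CC(=O)OCc1ccccc1 | starting material
12 | methyl hex-2-ynoate | CCCC#CC(=O)OC | starting material
13 | 5-benzyl 1-methyl (2Z)-4-acetyl-3-propylpent-2-enedioate (Michael adduct, cis-enoate isomer drawn; C4 enolisable and not configured) | CCC/C(=C/C(=O)OC)/C(C(C)=O)C(=O)OCc1ccccc1 | intermediate (not isolated)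
14 | benzyl 2-methyl-6-oxo-4-propyl-6H-pyran-3-carboxylate | CCCC1=CC(=O)OC(C)=C1C(=O)OCc1ccccc1 | intermediate
15 | sodium enolate of 5-benzyl 1-methyl (2Z)-4-acetyl-3-propylpent-2-enedioate (ring-opened 14, ring geometry retained) | CCC/C(=C/C(=O)OC)/C(C(=O)OCc1ccccc1)=C(\[O-])C.[Na+] | intermediate (not isolated)
16 | 5-benzyl 1-methyl (2Z,4E)-4-(1-methoxyethylidene)-3-propylpent-2-enedioate | CCC/C(=C/C(=O)OC)/C(C(=O)OCc1ccccc1)=C(\OC)C | intermediate
17 | benzyl 2-methoxy-4-oxo-6-propylcyclohexa-1,5-diene-1-carboxylate | CCCC1=CC(=O)CC(OC)=C1C(=O)OCc1ccccc1 | intermediate (not isolated)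
18 | benzyl 4-hydroxy-2-methoxy-6-propylbenzoate | CCCc1cc(O)cc(OC)c1C(=O)OCc1ccccc1 | intermediate
19 | 2,4-dimethoxy-6-pentylbenzoic trifluoroacetic anhydride | CCCCCc1cc(OC)cc(OC)c1C(=O)OC(=O)C(F)(F)F | intermediate (not isolated)
20 | benzyl 4-[(2,4-dimethoxy-6-pentylbenzoyl)oxy]-2-methoxy-6-propylbenzoate | CCCCCc1cc(OC)cc(OC)c1C(=O)Oc1cc(CCC)c(C(=O)OCc2ccccc2)c(OC)c1 | intermediate
21 | 4-[(2,4-dimethoxy-6-pentylbenzoyl)oxy]-2-methoxy-6-propylbenzoic acid | CCCCCc1cc(OC)cc(OC)c1C(=O)Oc1cc(CCC)c(C(=O)O)c(OC)c1 | target

**Step count and risks**

Total steps: 10. Longest linear sequence: 7 steps (steps 1, 2, 3, 4, 5, 9, 10); the ring B branch (steps 6, 7, 8) joins at step 9.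

The three steps most likely to fail:

Step 3 (the same closure recurs in step 8). Deprotonation on the pentyl side or intermolecular Claisen condensation may outrun the intramolecular acylation, so that the chain oligomerises or returns unchanged instead of closing. The fallback leaves the ketone unmasked and sets out from 4. Prolonged heating with NaOMe (3 equiv) in MeOH should open the lactone and let the acetyl methyl group close onto the cis ester in the classical Michael–Claisen manner, giving methyl 2,4-dihydroxy-6-pentylbenzoate F1. Exhaustive methylation (excess Me2SO4, K2CO3, acetone, reflux) then returns to the route at 9. The differentiation of the two oxygens is given up, which ring A can afford because both end up methylated.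

Step 2. The ambident ring-opened enolate may be methylated at carbon (C1, or C5 through the enoate) instead of at oxygen, or may relactonise to 4 during work-up. The fallback forms the C1–C6 bond by cross-coupling with the enol ether already in place and sets out from 2. Stannylcupration under equilibrating conditions (Li[Cu(SPh)(SnBu3)], THF, −48 °C, then MeOH) should give methyl (2Z)-3-(tributylstannyl)oct-2-enoate F2, with tin cis to the ester. Commercial methyl (2E)-3-methoxybut-2-enoate F3 is brominated at its nucleophilic α-carbon (NBS, CH2Cl2, 0 °C) to methyl (2Z)-2-bromo-3-methoxybut-2-enoate F4. Stille coupling of F2 with F4 (Pd(PPh3)4, CuI, CsF, DMF, 45 °C), with retention at both alkenes, returns to the route at 6.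

Step 7. Methoxide may exchange the benzyl ester for a methyl ester while the lactone is opened (the methoxide released in step 8 could do the same), leaving ring B with an acid protecting group that hydrogenolysis cannot remove. The fallback carries ring B as methyl esters and brings in the benzyl group last; it sets out from 1 and 12. The conditions of steps 1, 2 and 3 should give in turn methyl 2-methyl-6-oxo-4-propyl-6H-pyran-3-carboxylate F5, dimethyl (2Z,4E)-4-(1-methoxyethylidene)-3-propylpent-2-enedioate F6 and methyl 4-hydroxy-2-methoxy-6-propylbenzoate F7. Saponification (KOH, DMSO/H2O, 100 °C, cold acidification) gives 4-hydroxy-2-methoxy-6-propylbenzoic acid F8. Selective alkylation of the carboxylate (BnBr, KHCO3, DMF, rt) returns to the route at 18.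

**Further compounds**

F1 | step 3 | methyl 2,4-dihydroxy-6-pentylbenzoate | CCCCCc1cc(O)cc(O)c1C(=O)OC
F2 | step 2 | methyl (2Z)-3-(tributylstannyl)oct-2-enoate | CCCCC/C(=C/C(=O)OC)[Sn](CCCC)(CCCC)CCCC
F3 | step 2 | methyl (2E)-3-methoxybut-2-enoate | CO/C(C)=C/C(=O)OC
F4 | step 2 | methyl (2Z)-2-bromo-3-methoxybut-2-enoate | CO/C(C)=C(\Br)C(=O)OC
F5 | step 7 | methyl 2-methyl-6-oxo-4-propyl-6H-pyran-3-carboxylate | CCCC1=CC(=O)OC(C)=C1C(=O)OC
F6 | step 7 | dimethyl (2Z,4E)-4-(1-methoxyethylidene)-3-propylpent-2-enedioate | CCC/C(=C/C(=O)OC)/C(C(=O)OC)=C(\OC)C
F7 | step 7 | methyl 4-hydroxy-2-methoxy-6-propylbenzoate | CCCc1cc(O)cc(OC)c1C(=O)OC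
F8 | step 7 | 4-hydroxy-2-methoxy-6-propylbenzoic acid | CCCc1cc(O)cc(OC)c1C(=O)O
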